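**Plan**
- Retrosynthesis: the three O-benzyl groups (5-O, 6-O, 3'-O) are removed first. Next the C2–C1' bond between ring C and ring B is cut, giving the flat, achiral 3-methoxychromone 8 and arylboronic acid 13. Ring C is then cut at the one-carbon unit C2 (O1–C2 and C2=C3) and at the acyl bond C4–C4a, giving 3,4,5-trimethoxyphenol 1 and methoxyacetic acid 2.
- Forward: ring A is bought and C4–C4a is made by ortho-acylation. Ring C is closed as a 4H-chromen-4-one with a formamide acetal, BCl3 frees only 5-OH and 6-OH, both are benzylated, and ring B is joined last at C2.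
- Enabling feature: at the chromone oxidation level C2 is the β-carbon of the vinylogous ester O1–C2=C3–C4=O of ring C, so it accepts an aryl–rhodium species. After the addition C3–H is α to C4=O and can epimerise, whereas C2 cannot as long as O1–C2 stays closed.
- Stereochemistry: C2 (R) comes from the chiral diene on rhodium. C3 (R) is relayed from C2 by equilibrating the cis/trans mixture through the enol to the 2,3-trans (diequatorial) isomer.
- Helpers: the C2=C3 double bond is the activating element and is used up in the key step. The benzyl ethers keep the 5,6-catechol from binding the boronic acid and from forming a deactivating phenoxide, and they leave in the last step.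

Key step: step 7

Assumption: (S,S)-Ph-bod* is taken as the ligand antipode that addresses the Re face of C2, by the quadrant model that holds for cyclic enones; should the sense be opposite, the (R,R) ligand is used and nothing else changes.

**Route**

Step 1
Reactants: 1 3,4,5-trimethoxyphenol; 2 methoxyacetic acid
Product: 3 1-(6-hydroxy-2,3,4-trimethoxyphenyl)-2-methoxyethan-1-one
Conditions: BF3·OEt2 (as solvent), 80 °C; aq. NaOAc work-up
Reagents that add atoms: none
Why: BF3-mediated Friedel–Crafts (Fries-type) ortho-acylation of an activated phenol with a carboxylic acid, in which the two positions ortho to OH of symmetric 1 are equivalent and are the only free ring positions, so a single regioisomer can form.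

Step 2
Reactants: 3 1-(6-hydroxy-2,3,4-trimethoxyphenyl)-2-methoxyethan-1-one
Product: 5 3,5,6,7-tetramethoxy-4H-chromen-4-one, via enaminone 4 (not isolated)
Conditions: DMF-DMA (3 equiv), toluene, 100 °C; then AcOH, 60 °C
Reagents that add atoms: N,N-dimethylformamide dimethyl acetal COC(OC)N(C)C
Why: Amide-acetal condensation at the OCH2 group next to the ketone followed by 6-endo addition–elimination of the ortho-phenol with loss of dimethylamine, the standard chromone/isoflavone ring synthesis from 2-hydroxyaryl ketones.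

Step 3
Reactants: 5 3,5,6,7-tetramethoxy-4H-chromen-4-one
Product: 7 5,6-dihydroxy-3,7-dimethoxy-4H-chromen-4-one, via cyclic chloroboronate 6 (not isolated)
Conditions: BCl3 (3 equiv), CH2Cl2, −78 °C to rt; then H2O
Reagents that add atoms: none
Why: Chelation-relayed Lewis-acid cleavage of aryl methyl ethers, in which boron bound to C4=O cleaves the peri 5-OMe and the resulting 5-O–BCl2 group cleaves the neighbouring 6-OMe by closing the five-membered dioxaborole 6, the pattern known for 2,3,4-trimethoxyaryl carbonyl compounds, while 7-OMe and the vinylic 3-OMe have no free chelating partner.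

Step 4
Reactants: 7 5,6-dihydroxy-3,7-dimethoxy-4H-chromen-4-one
Product: 8 5,6-bis(benzyloxy)-3,7-dimethoxy-4H-chromen-4-one
Conditions: BnBr (3 equiv), K2CO3 (4 equiv), DMF, 60 °C, Ar
Reagents that add atoms: benzyl bromide BrCc1ccccc1
Why: Williamson ether synthesis, in which excess bromide in warm DMF also alkylates the hydrogen-bonded 5-OH as is usual for 5-hydroxychromones and flavones, and anhydrous carbonate under argon spares the C2-unsubstituted pyranone and the catechol.

Step 5
Reactants: 9 5-bromo-2-methoxyphenol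
Product: 10 2-(benzyloxy)-4-bromo-1-methoxybenzene
Conditions: BnBr (1.1 equiv), K2CO3, acetone, reflux
Reagents that add atoms: benzyl bromide BrCc1ccccc1
Why: Williamson ether synthesis on a simple unhindered phenol, with the bromine already para to OMe as ring B requires.

Step 6
Reactants: 10 2-(benzyloxy)-4-bromo-1-methoxybenzene
Product: 13 [3-(benzyloxy)-4-methoxyphenyl]boronic acid, via aryllithium 11 (not isolated), via lithium triisopropoxyborate 12 (not isolated)
Conditions: n-BuLi, THF, −78 °C; B(OiPr)3, −78 °C to rt; 1 M HCl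
Reagents that add atoms: triisopropyl borate CC(C)OB(OC(C)C)OC(C)C; water O
Why: Bromine–lithium exchange at −78 °C is faster than benzylic deprotonation, and borate trapping with acidic hydrolysis is the standard arylboronic acid synthesis.

Step 7
Reactants: 8 5,6-bis(benzyloxy)-3,7-dimethoxy-4H-chromen-4-one; 13 [3-(benzyloxy)-4-methoxyphenyl]boronic acid
Product: 16 (2R,3R)-5,6-bis(benzyloxy)-2-[3-(benzyloxy)-4-methoxyphenyl]-3,7-dimethoxy-2,3-dihydro-4H-chromen-4-one, via cis epimer 14 (not isolated), via enol 15 (not isolated)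
Conditions: [RhCl(C2H4)2]2 (2.5 mol %), (S,S)-Ph-bod* = (1S,4S)-2,5-diphenylbicyclo[2.2.2]octa-2,5-diene (5.5 mol %), KOH (10 mol %), 13 (2 equiv), toluene/H2O 10:1, 50 °C; then aqueous layer removed, TsOH·H2O (20 mol %), 60 °C
Reagents that add atoms: none
Why: Proposed new method: the closest known reaction types are the Rh(I)/chiral-diene Hayashi–Miyaura 1,4-addition of arylboronic acids to C3-unsubstituted chromones and the same addition to trisubstituted acceptors such as 1-nitrocyclohexene with later cis-to-trans equilibration, but an acceptor of the 3-alkoxychromone class has not been shown, hence the label. In the mechanism 13 transmetalates to the Rh–OH complex, the aryl–Rh(diene) species binds C2=C3 of 8 and inserts syn so that the aryl group goes to C2, the β-carbon of the vinylogous ester O1–C2=C3–C4=O, and the resulting oxa-π-allyl rhodium enolate (which the 3-OMe oxygen can chelate) is cleaved by water to the ketone and Rh–OH. No ring is closed, and C2 is set by the catalyst, whose C2-symmetric diene leaves open only the quadrant in which the Re face of C2 (O1 > C3 > H) meets the aryl group, which gives 2R. C3 is first set kinetically by protonation anti to the pseudo-axial C2-aryl group, which should favour cis epimer 14, but because C3–H is α to C4=O the acid treatment interconverts 14 and 16 through enol 15 and should funnel the mixture into the trans isomer with 2-aryl and 3-OMe both equatorial, so that 3R is relayed from 2R under thermodynamic control. Selectivity for 1,4- over 1,2-addition is secured by the electron-rich C4 carbonyl of 8 flanked by 5-OBn and by the shielding of the product ketone between 5-OBn and 3-OMe. The integrity of C2 requires that O1–C2 is not opened by retro-oxa-Michael reaction of an enolate, which is why hydroxide is only catalytic and buffered by excess 13 and why the C3 equilibration runs through the neutral enol under acid and not through the enolate under base.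

Step 8
Reactants: 16 (2R,3R)-5,6-bis(benzyloxy)-2-[3-(benzyloxy)-4-methoxyphenyl]-3,7-dimethoxy-2,3-dihydro-4H-chromen-4-one
Product: 17 (2R,3R)-5,6-dihydroxy-2-(3-hydroxy-4-methoxyphenyl)-3,7-dimethoxy-2,3-dihydro-4H-chromen-4-one
Conditions: H2 (1 atm), 10% Pd/C, EtOAc/MeOH 1:1, rt; work-up under Ar
Reagents that add atoms: none
Why: Heterogeneous catalytic hydrogenolysis of aryl benzyl ethers, the usual end game for benzyl-protected dihydroflavonols, runs under neutral conditions so that neither C2 nor the enolisable C3 is disturbed.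

**Compound list**
1 | 3,4,5-trimethoxyphenol | COc1cc(O)cc(OC)c1OC | starting material
2 | methoxyacetic acid | COCC(=O)O | starting material
3 | 1-(6-hydroxy-2,3,4-trimethoxyphenyl)-2-methoxyethan-1-one | COCC(=O)c1c(O)cc(OC)c(OC)c1OC | intermediate
4 | 3-(dimethylamino)-1-(6-hydroxy-2,3,4-trimethoxyphenyl)-2-methoxyprop-2-en-1-one (double-bond geometry not defined, not isolated) | CN(C)C=C(OC)C(=O)c1c(O)cc(OC)c(OC)c1OC | intermediate
5 | 3,5,6,7-tetramethoxy-4H-chromen-4-one | COc1coc2cc(OC)c(OC)c(OC)c2c1=O | intermediate
6 | cyclic 5,6-O-chloroboronate of 5,6-dihydroxy-3,7-dimethoxychromone (not isolated) | COc1coc2cc(OC)c3OB(Cl)Oc3c2c1=O | intermediate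
7 | 5,6-dihydroxy-3,7-dimethoxy-4H-chromen-4-one | COc1coc2cc(OC)c(O)c(O)c2c1=O | intermediate
8 | 5,6-bis(benzyloxy)-3,7-dimethoxy-4H-chromen-4-one | COc1coc2cc(OC)c(OCc3ccccc3)c(OCc3ccccc3)c2c1=O | intermediate
9 | 5-bromo-2-methoxyphenol | COc1ccc(Br)cc1O | starting material
10 | 2-(benzyloxy)-4-bromo-1-methoxybenzene | COc1ccc(Br)cc1OCc1ccccc1 | intermediate
11 | [3-(benzyloxy)-4-methoxyphenyl]lithium (not isolated) | [Li]c1ccc(OC)c(OCc2ccccc2)c1 | intermediate
12 | lithium [3-(benzyloxy)-4-methoxyphenyl]triisopropoxyborate (not isolated) | [Li+].COc1ccc([B-](OC(C)C)(OC(C)C)OC(C)C)cc1OCc1ccccc1 | intermediate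
13 | [3-(benzyloxy)-4-methoxyphenyl]boronic acid | COc1ccc(B(O)O)cc1OCc1ccccc1 | intermediate
14 | (2R,3S)-5,6-bis(benzyloxy)-2-[3-(benzyloxy)-4-methoxyphenyl]-3,7-dimethoxy-2,3-dihydro-4H-chromen-4-one (2,3-cis, not isolated) | COc1ccc([C@H]2Oc3cc(OC)c(OCc4ccccc4)c(OCc4ccccc4)c3C(=O)[C@H]2OC)cc1OCc1ccccc1 | intermediate
15 | (2R)-5,6-bis(benzyloxy)-2-[3-(benzyloxy)-4-methoxyphenyl]-3,7-dimethoxy-2H-chromen-4-ol (enol, not isolated) | COc1ccc([C@H]2Oc3cc(OC)c(OCc4ccccc4)c(OCc4ccccc4)c3C(O)=C2OC)cc1OCc1ccccc1 | intermediate
16 | (2R,3R)-5,6-bis(benzyloxy)-2-[3-(benzyloxy)-4-methoxyphenyl]-3,7-dimethoxy-2,3-dihydro-4H-chromen-4-one (2,3-trans) | COc1ccc([C@H]2Oc3cc(OC)c(OCc4ccccc4)c(OCc4ccccc4)c3C(=O)[C@@H]2OC)cc1OCc1ccccc1 | intermediate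
17 | (2R,3R)-5,6-dihydroxy-2-(3-hydroxy-4-methoxyphenyl)-3,7-dimethoxy-2,3-dihydro-4H-chromen-4-one | COc1ccc([C@H]2Oc3cc(OC)c(O)c(O)c3C(=O)[C@@H]2OC)cc1O | target

**Step count**
Total step count: 8. Longest linear sequence: 6 (steps 1, 2, 3, 4, 7, 8).

**Steps most likely to fail**

**1. Step 7 (Proposed new method).**
What may go wrong:
- Migratory insertion of aryl–rhodium into the trisubstituted, doubly oxygen-substituted C2=C3 bond may be so slow that protodeboronation uses up the nucleophile.
- C2 may partly racemise by reversible opening of the O1–C2 bond.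
- The thermodynamic bias at C3 may be too small during the equilibration.

The fallback uses known chemistry only. The aryl group is added to a chromone without a C3 substituent, the substrate class for which the asymmetric 1,4-addition is established, and the 3-oxygen is brought in afterwards under kinetic substrate control. It sets out from 1 (and uses 13) and comes back to the route at 16. Compound 1 is acylated with acetic acid in BF3·OEt2 to 1-(6-hydroxy-2,3,4-trimethoxyphenyl)ethan-1-one F1. DMF-DMA converts this into the enaminone F2, which acid closes to 5,6,7-trimethoxy-4H-chromen-4-one F3. BCl3 as in step 3 leads through the cyclic chloroboronate F4 to 5,6-dihydroxy-7-methoxy-4H-chromen-4-one F5, and benzylation as in step 4 gives 5,6-bis(benzyloxy)-7-methoxy-4H-chromen-4-one F6. Rh/(S,S)-Ph-bod*-catalysed addition of 13 should then give the (S)-flavanone F7. Soft enolisation (TMSOTf, Et3N, CH2Cl2, 0 °C, no free enolate) gives the silyl enol ether F8. Rubottom oxidation (dimethyldioxirane, −40 °C; then citric acid, MeOH) should occur anti to the pseudo-axial C2-aryl group and give the trans-(2R,3R)-3-hydroxyflavanone F9. O-methylation without base-induced enolisation (Me3OBF4, 1,8-bis(dimethylamino)naphthalene, CH2Cl2) delivers 16.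

**2. Step 3.**
What may go wrong:
- Cleavage may stop after the 5-OMe group.
- Competing chelation of boron between C4=O and the 3-OMe oxygen may cause loss of the 3-methyl ether.

In the fallback the 6-oxygen is free from the start, so only the single, most reliable peri 5-O-demethylation remains. It sets out from 2 and comes back to the route at 7, through the same chloroboronate 6. Compound 2 is condensed in BF3·OEt2 with 2,6-dimethoxybenzene-1,4-diol F10, which is bought or made from 2,6-dimethoxy-1,4-benzoquinone with Na2S2O4 and has only one kind of ring C–H. This gives 1-(3,6-dihydroxy-2,4-dimethoxyphenyl)-2-methoxyethan-1-one F11. A Vilsmeier-type ring closure that tolerates free phenols (BF3·OEt2, DMF, MsCl, 60 °C) gives 6-hydroxy-3,5,7-trimethoxy-4H-chromen-4-one F12. BCl3 (2 equiv, −78 to 0 °C) then removes only the 5-methyl group.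

**3. Step 4.**
What may go wrong:
- Alkylation of the hydrogen-bonded 5-OH may be incomplete.
- Base may open the C2-unsubstituted pyranone.
- The catecholate may oxidise in air.

In the fallback both oxygens are capped at once in a temporary ring under base-free conditions. It sets out from 7 and comes back to the route at 17. Compound 7 is heated with dichlorodiphenylmethane (diphenyl ether, 170 °C) to the 5,6-O-diphenylmethylene ketal F13. This ketal also ties the 5-oxygen away from C4=O. F13 is taken through the conditions of step 7 with 13, by way of the cis epimer F14 and the enol F15, to the trans-(2R,3R) adduct F16. One hydrogenolysis (H2, Pd(OH)2/C, THF/MeOH) removes the ketal and the benzyl ether to give 17.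

**Further compounds**
F1 | step 7 | 1-(6-hydroxy-2,3,4-trimethoxyphenyl)ethan-1-one | CC(=O)c1c(O)cc(OC)c(OC)c1OC
F2 | step 7 | (E)-3-(dimethylamino)-1-(6-hydroxy-2,3,4-trimethoxyphenyl)prop-2-en-1-one | CN(C)/C=C/C(=O)c1c(O)cc(OC)c(OC)c1OC
F3 | step 7 | 5,6,7-trimethoxy-4H-chromen-4-one | COc1cc2occc(=O)c2c(OC)c1OC
F4 | step 7 | cyclic 5,6-O-chloroboronate of 5,6-dihydroxy-7-methoxychromone | COc1cc2occc(=O)c2c2OB(Cl)Oc12
F5 | step 7 | 5,6-dihydroxy-7-methoxy-4H-chromen-4-one | COc1cc2occc(=O)c2c(O)c1O
F6 | step 7 | 5,6-bis(benzyloxy)-7-methoxy-4H-chromen-4-one | COc1cc2occc(=O)c2c(OCc2ccccc2)c1OCc1ccccc1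
F7 | step 7 | (2S)-5,6-bis(benzyloxy)-2-[3-(benzyloxy)-4-methoxyphenyl]-7-methoxy-2,3-dihydro-4H-chromen-4-one | COc1ccc([C@H]2Oc3cc(OC)c(OCc4ccccc4)c(OCc4ccccc4)c3C(=O)C2)cc1OCc1ccccc1
F8 | step 7 | (2S)-5,6-bis(benzyloxy)-2-[3-(benzyloxy)-4-methoxyphenyl]-7-methoxy-4-(trimethylsilyloxy)-2H-chromene | COc1ccc([C@H]2Oc3cc(OC)c(OCc4ccccc4)c(OCc4ccccc4)c3C(O[Si](C)(C)C)=C2)cc1OCc1ccccc1
F9 | step 7 | (2R,3R)-5,6-bis(benzyloxy)-2-[3-(benzyloxy)-4-methoxyphenyl]-3-hydroxy-7-methoxy-2,3-dihydro-4H-chromen-4-one | COc1ccc([C@H]2Oc3cc(OC)c(OCc4ccccc4)c(OCc4ccccc4)c3C(=O)[C@@H]2O)cc1OCc1ccccc1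
F10 | step 3 | 2,6-dimethoxybenzene-1,4-diol | COc1cc(O)cc(OC)c1O
F11 | step 3 | 1-(3,6-dihydroxy-2,4-dimethoxyphenyl)-2-methoxyethan-1-one | COCC(=O)c1c(O)cc(OC)c(O)c1OC
F12 | step 3 | 6-hydroxy-3,5,7-trimethoxy-4H-chromen-4-one | COc1coc2cc(OC)c(O)c(OC)c2c1=O
F13 | step 4 | 5,6-O-diphenylmethylene ketal of 5,6-dihydroxy-3,7-dimethoxy-4H-chromen-4-one | COc1coc2cc(OC)c3OC(c4ccccc4)(c4ccccc4)Oc3c2c1=O
F14 | step 4 | (2R,3S)-2-[3-(benzyloxy)-4-methoxyphenyl]-3,7-dimethoxy-5,6-(diphenylmethylenedioxy)-2,3-dihydro-4H-chromen-4-one (2,3-cis) | COc1ccc([C@H]2Oc3cc(OC)c4OC(c5ccccc5)(c5ccccc5)Oc4c3C(=O)[C@H]2OC)cc1OCc1ccccc1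
F15 | step 4 | (2R)-2-[3-(benzyloxy)-4-methoxyphenyl]-3,7-dimethoxy-5,6-(diphenylmethylenedioxy)-2H-chromen-4-ol (enol) | COc1ccc([C@H]2Oc3cc(OC)c4OC(c5ccccc5)(c5ccccc5)Oc4c3C(O)=C2OC)cc1OCc1ccccc1
F16 | step 4 | (2R,3R)-2-[3-(benzyloxy)-4-methoxyphenyl]-3,7-dimethoxy-5,6-(diphenylmethylenedioxy)-2,3-dihydro-4H-chromen-4-one (2,3-trans) | COc1ccc([C@H]2Oc3cc(OC)c4OC(c5ccccc5)(c5ccccc5)Oc4c3C(=O)[C@@H]2OC)cc1OCc1ccccc1
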